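All runs are simulated with constants of no real substance; noise was put on by code.

Which charge of coupling partner should your next flask get, 0.950 equiv as in birch or 1.40 equiv as in ash, and is 8.0 d long enough?

in all of them: starting material 0.10 M; free catalyst 0.13 mol%

| run | coupling partner | remark | time |
|---|---|---|---|
| south-west | 1 equiv | run made earlier |  |
| north-west | 1.1 equiv | run made earlier |  |
| north-east | 1.3 equiv | run made earlier |  |
| birch | 0.950 equiv |  | 8.0 d |
| ash | 1.40 equiv |  | 8.0 d |

| run | time / d | catalyst intermediate C / % | starting material / % | catalyst intermediate B / % | product / % |
|---|---|---|---|---|---|
| south-west | 1.04 | 0 | 78 | 0 | 21 |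
| south-west | 2.08 | 0 | 56 | 1 | 42 |
| south-west | 3.00 | 0 | 39 | 0 | 60 |
| south-west | 4.00 | 0 | 28 | 0 | 76 |
| north-west | 0.333 | 3 | 92 | 0 | 9 |
| north-west | 0.833 | 0 | 81 | 0 | 18 |
| north-west | 1.67 | 0 | 64 | 2 | 36 |
| north-west | 4.00 | 0 | 24 | 1 | 73 |
| north-east | 1.04 | 0 | 76 | 0 | 24 |
| north-east | 2.08 | 0 | 53 | 0 | 44 |
| north-east | 3.00 | 0 | 38 | 0 | 60 |
| north-east | 4.00 | 0 | 22 | 0 | 78 |

(each reading ± 1.5 percentage points)

1. which of these there is most of at the end, counted by the starting material in it, birch (starting material / catalyst intermediate C / product / catalyst intermediate B)
2. which of these there is most of at the end, counted by the starting material in it, ash (starting material / catalyst intermediate C / product / catalyst intermediate B)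
3. amount of the one of these that there is most of at the end, in percent of the starting material charged, birch
4. amount of the one of these that there is most of at the end, in percent of the starting material charged, ash

- on the list of suspects stand: starting material + free catalyst -> catalyst intermediate A; catalyst intermediate A -> catalyst intermediate B; coupling partner + catalyst intermediate B -> catalyst intermediate C; catalyst intermediate C -> free catalyst + product

Start with the rate. At 4.00 d product reads 76 % with 1 equiv of partner, 73 % with 1.1 equiv and 78 % with 1.3 equiv. The 1.1 equiv run reads less than the 1 equiv run, so over this range the order in partner reads near zero, and extra partner buys you no visible speed.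

Partner matters elsewhere. On the suspected steps each product takes one starting material and one partner, so birch can make 95.0 % and ash 100 %. The smaller charge (the limiting reagent), in percent of the starting material charged, is the cap.

Now the time. The north-east run left 22 % starting material at 4.00 d. A first-order loss would square that fraction in twice the time, leaving 4.84 %. Its readings of 76 %, 53 %, 38 % and 22 % fall nearly in a line, so for a flask with partner in excess I take that as an upper estimate.

My call is to keep 8.0 d and choose the charge by what you can afford to leave behind. At its cap, birch leaves 5.00 % of the starting material unconverted, while ash at its cap leaves 28.6 % of its partner charge.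

The forecast names product for birch and product for ash, at 94 % and 97.5 %, and among its grounds is that “the partner is close to zero order”. Its birch figure sits below my cap of 95.0 %.

The flask gives product in birch at 94.9 % and product in ash at 99.7 %, so both choices of the forecast hold and both its amounts lie within their margins.

    starting material + free catalyst → catalyst intermediate A (k = 430 L mol⁻¹ h⁻¹)
    catalyst intermediate A → catalyst intermediate B (k = 41.0 h⁻¹)
    coupling partner + catalyst intermediate B → catalyst intermediate C (k = 810 L mol⁻¹ h⁻¹)
    catalyst intermediate C → free catalyst + product (k = 13.0 h⁻¹)

Has it come to rest? Ten times the time, 80.0 d, takes birch product from 94.9 % to 95.0 %, its cap of 95.0 %, with partner at 0 % of its charge and 4.87 % starting material still there. Ash moves from 99.7 % to 100 %, its cap of 100 %, with 28.6 % of its partner unused. For a neighbour of birch charged with 0.380 equiv of partner the cap reads 38.0 %, and that flask stands at 8.0 d with 38.0 % product beside 61.9 % starting material.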